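**Retrosynthetic overview**
1. Locants: ring A (cyclopentane) is C2–C3–C4–C5–C6, ring B (cyclohexane) is C1–C2–C6–C7–C8–C9; C10 is the methylene on C1, C11/C12 the ethylidene on C5. The O9 angelate and the O4 acetate are attached last (steps 19–21).
2. Ring B is closed at C1–C9 by an intramolecular Nozaki–Hiyama–Kishi reaction of a C1 enol triflate with a C9 aldehyde (step 18). The enabling feature is the 2-methylidenecyclohexan-1-ol array C10=C1–C9(O) of ring B next to the trans O8; the trans C2/C6 bonds of ring A hold C1 and C9 in a chair-like six-membered array.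
3. C9 with its oxygen comes from an α-alkoxymethyllithium added to a C8 Weinreb amide, followed by CBS reduction at C8 (steps 9–13). The C1 enol triflate comes from a vinyl group by Wacker oxidation and enolate triflation (steps 14–15).
4. The C6–C7 bond, both of its stereocentres and the (Z)-C5=C11 ethylidene arise in one Ireland–Claisen rearrangement of a C11 isovalerate (step 8).
5. Ring A is taken intact from (R)-4-silyloxycyclopentenone (vinyl-cuprate addition/elimination for C2, Luche reduction for C4, CBS reduction for C11; steps 1–6). Ring order: A (purchased), then B (step 18).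

Key step: step 18

Assumption: (R)-4-silyloxycyclopentenone, tributyl(iodomethyl)stannane and angelic acid are taken as purchasable; TBS = tert-butyldimethylsilyl, PMB = 4-methoxybenzyl.

**Route**

Step 1
Reactants: 1 (4R)-4-[(tert-butyldimethylsilyl)oxy]cyclopent-2-en-1-one; 2 vinylmagnesium bromide
Product: 4 (4S)-4-ethenylcyclopent-2-en-1-one, via conjugate adduct 3 (not isolated)
Conditions: 2 (1.3 equiv), CuI (10 mol %), THF, −78 °C; aq. NH4Cl; then DBU (1.05 equiv), CH2Cl2, −20 °C
Reagents that add atoms: none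
Why: Copper-catalysed conjugate addition of the Grignard reagent occurs anti to the silyloxy group, and E1cB loss of silanol from β-silyloxy ketone 3 then moves the enone so that the chirality of 1 is transferred to the vinyl-bearing carbon (future C2) of 4.

Step 2
Reactants: 4 (4S)-4-ethenylcyclopent-2-en-1-one
Product: 5 (4S)-4-ethenyl-2-iodocyclopent-2-en-1-one
Conditions: I2, pyridine, CH2Cl2, 0 °C → rt
Reagents that add atoms: iodine, II
Why: α-Iodination of the enone by conjugate addition of pyridine, iodination of the enolate and elimination (Baylis–Hillman-type addition–elimination), which leaves the future C2 stereocentre untouched.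

Step 3
Reactants: 5 (4S)-4-ethenyl-2-iodocyclopent-2-en-1-one
Product: 6 (1S,4S)-4-ethenyl-2-iodocyclopent-2-en-1-ol
Conditions: NaBH4, CeCl3·7H2O, MeOH, −78 °C
Reagents that add atoms: none
Why: Luche 1,2-reduction in which hydride adds to the carbonyl face anti to the vinyl group, so the new carbinol (future C4) should be cis to the vinyl substituent.

Step 4
Reactants: 6 (1S,4S)-4-ethenyl-2-iodocyclopent-2-en-1-ol
Product: 7 tert-butyl{[(1S,4S)-4-ethenyl-2-iodocyclopent-2-en-1-yl]oxy}dimethylsilane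
Conditions: TBSCl, imidazole, DMF, rt
Reagents that add atoms: tert-butyl(chloro)dimethylsilane, CC(C)(C)[Si](C)(C)Cl
Why: Silyl ether formation at the allylic alcohol with imidazole as base; no stereocentre is affected.

Step 5
Reactants: 7 alkenyl iodide silyl ether; 8 N-methoxy-N-methylacetamide
Product: 10 1-{(3S,5S)-5-[(tert-butyldimethylsilyl)oxy]-3-ethenylcyclopent-1-en-1-yl}ethan-1-one, via alkenyllithium 9 (not isolated)
Conditions: t-BuLi (2.1 equiv), Et2O, −78 °C; then 8, −78 → 0 °C; aq. NH4Cl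
Reagents that add atoms: tert-butyllithium, CC(C)(C)[Li] (supplies the lithium of 9)
Why: Iodine–lithium exchange gives alkenyllithium 9, which is acylated once by the Weinreb amide through its chelated tetrahedral adduct (Weinreb ketone synthesis).

Step 6
Reactants: 10 methyl ketone (1-acetylcyclopentene)
Product: 11 (1R)-1-{(3S,5S)-5-[(tert-butyldimethylsilyl)oxy]-3-ethenylcyclopent-1-en-1-yl}ethan-1-ol
Conditions: (S)-2-methyl-CBS-oxazaborolidine [(3aS)-1-methyl-3,3-diphenyltetrahydro-1H,3H-pyrrolo[1,2-c][1,3,2]oxazaborole] (20 mol %), catecholborane, toluene, −78 °C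
Reagents that add atoms: none
Why: Corey–Bakshi–Shibata reduction in which the (S)-oxazaborolidine treats the cyclopentenyl group as the large substituent and should give the (R)-carbinol at C11, while catecholborane does not hydroborate the vinyl group at this temperature.

Step 7
Reactants: 11 (R)-allylic alcohol; 12 3-methylbutanoyl chloride
Product: 13 (1R)-1-{(3S,5S)-5-[(tert-butyldimethylsilyl)oxy]-3-ethenylcyclopent-1-en-1-yl}ethyl 3-methylbutanoate
Conditions: 12, pyridine, DMAP (cat.), CH2Cl2, 0 °C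
Reagents that add atoms: none
Why: O-Acylation of the secondary allylic alcohol by the acid chloride under nucleophilic catalysis, with retention at C11.

Step 8
Reactants: 13 isovalerate ester
Product: 16 (2S)-2-{(1R,2Z,3S,5S)-3-[(tert-butyldimethylsilyl)oxy]-5-ethenyl-2-ethylidenecyclopentyl}-3-methylbutanoic acid, via silyl ketene acetal 14 (not isolated), via trimethylsilyl ester 15 (not isolated)
Conditions: LiN(i-Pr)2 (1.2 equiv), THF, −78 °C; Me3SiCl, −78 °C → rt, then 50 °C; 1 M HCl
Reagents that add atoms: chlorotrimethylsilane, C[Si](C)(C)Cl (supplies the silyl groups of 14 and 15)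
Why: Ireland–Claisen rearrangement: kinetic enolisation in THF gives ketene acetal 14 with the isopropyl group cis to the allylic oxygen, and a chair transition state with the C11 methyl group equatorial transfers chirality from C11 so that C7 bonds to the face of C6 anti to the vinyl and silyloxy groups, which should set C6 (R), C7 (S) and the (Z)-ethylidene (methyl cis to C4) in one event.

Step 9
Reactants: 16 carboxylic acid
Product: 17 (2S)-2-{(1R,2Z,3S,5S)-3-[(tert-butyldimethylsilyl)oxy]-5-ethenyl-2-ethylidenecyclopentyl}-N-methoxy-N,3-dimethylbutanamide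
Conditions: MeNH(OMe)·HCl, EDC·HCl, HOBt, i-Pr2NEt, CH2Cl2, 0 °C → rt
Reagents that add atoms: N,O-dimethylhydroxylamine hydrochloride, CNOC.Cl
Why: Carbodiimide-mediated amide coupling to the Weinreb amide under near-neutral conditions that should not enolise the hindered C7 centre.

Step 10
Reactants: 18 (4-methoxyphenyl)methanol; 19 tributyl(iodomethyl)stannane
Product: 20 tributyl{[(4-methoxyphenyl)methoxy]methyl}stannane
Conditions: NaH, THF–DMF, 0 °C → rt
Reagents that add atoms: none
Why: Williamson ether synthesis, SN2 displacement of the primary iodide by the sodium alkoxide of 18.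

Step 11
Reactants: 17 Weinreb amide; 20 alkoxymethylstannane
Product: 22 (3S)-3-{(1R,2Z,3S,5S)-3-[(tert-butyldimethylsilyl)oxy]-5-ethenyl-2-ethylidenecyclopentyl}-1-[(4-methoxyphenyl)methoxy]-4-methylpentan-2-one, via lithium reagent 21 (not isolated)
Conditions: 20 (2.5 equiv), n-BuLi, THF, −78 °C; then 17, −78 °C; aq. NH4Cl
Reagents that add atoms: n-butyllithium, CCCC[Li] (supplies the lithium of 21)
Why: Tin–lithium exchange gives α-alkoxymethyllithium 21, which adds once to the Weinreb amide because the chelated tetrahedral adduct persists until work-up (Weinreb ketone synthesis), and this brings in C9 with its oxygen.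

Step 12
Reactants: 22 α-alkoxy ketone
Product: 23 (2S,3S)-3-{(1R,2Z,3S,5S)-3-[(tert-butyldimethylsilyl)oxy]-5-ethenyl-2-ethylidenecyclopentyl}-1-[(4-methoxyphenyl)methoxy]-4-methylpentan-2-ol
Conditions: (S)-2-methyl-CBS-oxazaborolidine (50 mol %), catecholborane, toluene, −78 → −40 °C
Reagents that add atoms: none
Why: Corey–Bakshi–Shibata reduction: the catalyst distinguishes the branched C7 side (large) from the CH2OPMB side (small) and should give the (S)-carbinol at C8, the sense that Felkin–Anh-type attack anti to the cyclopentyl group also favours.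

Step 13
Reactants: 23 C8 alcohol
Product: 24 (2S,3S)-2-[(tert-butyldimethylsilyl)oxy]-3-{(1R,2Z,3S,5S)-3-[(tert-butyldimethylsilyl)oxy]-5-ethenyl-2-ethylidenecyclopentyl}-1-[(4-methoxyphenyl)methoxy]-4-methylpentane
Conditions: TBSOTf, 2,6-lutidine, CH2Cl2, −78 → 0 °C
Reagents that add atoms: tert-butyldimethylsilyl trifluoromethanesulfonate, CC(C)(C)[Si](C)(C)OS(=O)(=O)C(F)(F)F
Why: Silylation of the hindered secondary alcohol with the silyl triflate and a hindered pyridine base.

Step 14
Reactants: 24 bis-silyl ether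
Product: 25 1-{(1R,2S,3Z,4S)-4-[(tert-butyldimethylsilyl)oxy]-2-{(2S,3S)-2-[(tert-butyldimethylsilyl)oxy]-1-[(4-methoxyphenyl)methoxy]-4-methylpentan-3-yl}-3-ethylidenecyclopentyl}ethan-1-one
Conditions: PdCl2 (10 mol %), CuCl (1 equiv), O2 (1 atm), DMF–H2O (7:1), rt
Reagents that add atoms: water, O
Why: Tsuji–Wacker oxidation: Markovnikov hydroxypalladation of the monosubstituted alkene by divalent palladium and water gives the methyl ketone at C1, and the hindered trisubstituted ethylidene should not react.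

Step 15
Reactants: 25 methyl ketone
Product: 27 1-{(1R,2S,3Z,4S)-4-[(tert-butyldimethylsilyl)oxy]-2-{(2S,3S)-2-[(tert-butyldimethylsilyl)oxy]-1-[(4-methoxyphenyl)methoxy]-4-methylpentan-3-yl}-3-ethylidenecyclopentyl}ethenyl trifluoromethanesulfonate, via potassium enolate 26 (not isolated)
Conditions: KN(SiMe3)2, THF, −78 °C; then PhNTf2, −78 → 0 °C
Reagents that add atoms: potassium bis(trimethylsilyl)amide, C[Si](C)(C)[N-][Si](C)(C)C.[K+] (supplies the potassium of 26); N-phenylbis(trifluoromethanesulfonimide), O=S(=O)(N(c1ccccc1)S(=O)(=O)C(F)(F)F)C(F)(F)F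
Why: Kinetic deprotonation on the methyl side of the ketone by the hindered amide base and O-triflation of enolate 26 (enol triflate formation) put the leaving group on C1 next to the C10 methylene.

Step 16
Reactants: 27 enol triflate PMB ether
Product: 28 1-{(1R,2S,3Z,4S)-4-[(tert-butyldimethylsilyl)oxy]-2-{(2S,3S)-2-[(tert-butyldimethylsilyl)oxy]-1-hydroxy-4-methylpentan-3-yl}-3-ethylidenecyclopentyl}ethenyl trifluoromethanesulfonate
Conditions: DDQ, CH2Cl2–pH 7 buffer (10:1), 0 °C
Reagents that add atoms: none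
Why: Oxidative cleavage of the 4-methoxybenzyl ether (hydride abstraction by DDQ, then hydrolysis of the oxocarbenium ion) frees the C9 alcohol and should leave silyl ethers, enol triflate and alkenes intact.

Step 17
Reactants: 28 primary alcohol
Product: 29 1-{(1R,2S,3Z,4S)-4-[(tert-butyldimethylsilyl)oxy]-2-{(2S,3S)-2-[(tert-butyldimethylsilyl)oxy]-4-methyl-1-oxopentan-3-yl}-3-ethylidenecyclopentyl}ethenyl trifluoromethanesulfonate
Conditions: Dess–Martin periodinane, NaHCO3, CH2Cl2, 0 °C → rt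
Reagents that add atoms: none
Why: Dess–Martin oxidation of the primary alcohol under buffered conditions should give the α-silyloxy aldehyde without epimerising C8.

Step 18
Reactants: 29 enol triflate aldehyde
Product: 30 (1Z,2S,3aR,5S,6S,7S,7aR)-2,6-bis[(tert-butyldimethylsilyl)oxy]-1-ethylidene-4-methylidene-7-(propan-2-yl)octahydro-1H-inden-5-ol
Conditions: CrCl2 (6 equiv), NiCl2 (2 mol % relative to CrCl2), degassed DMF, 0.005 M, rt
Reagents that add atoms: none
Why: Zerovalent nickel, formed from NiCl2 by CrCl2, inserts into the C1–O bond of the enol triflate, the alkenylnickel species transmetalates to trivalent chromium, and the alkenylchromium adds to the C9 aldehyde with retention of the alkene position, so that C10 ends up as the exocyclic methylene and O9 is obtained as the free hydroxyl. The closest known reaction type is the intramolecular Nozaki–Hiyama–Kishi cyclisation of enol triflates or 2-iodoalk-1-enes onto aldehydes, a standard way to close 2-methylidenecycloalkanols. Ring B is closed in the 6-exo-trig mode (C1 attacks the carbonyl carbon C9, the oxygen stays outside the ring). The new C9 stereocentre is controlled by the chair-like closure that the trans C2/C6 bonds of ring A enforce: isopropyl at C7 equatorial, the C8 silyloxy group axial, and the aldehyde C=O antiperiplanar to the C8–O bond (Cornforth-type dipole minimisation), which should put O9 axial and trans to O8 and also avoids allylic strain with the emerging C1=C10 bond. The step needs chemoselective addition to the aldehyde without epimerising C8 and without intermolecular coupling; the non-basic, aldehyde-selective organochromium reagent, the silyl protection of O8 and high dilution should secure this.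

Step 19
Reactants: 30 bicyclic allylic alcohol; 31 angelic acid
Product: 33 (1Z,2S,3aR,5S,6S,7S,7aR)-2,6-bis[(tert-butyldimethylsilyl)oxy]-1-ethylidene-4-methylidene-7-(propan-2-yl)octahydro-1H-inden-5-yl (2Z)-2-methylbut-2-enoate, via mixed anhydride 32 (not isolated)
Conditions: 31, 2,4,6-trichlorobenzoyl chloride, Et3N, toluene, rt; then 30, toluene, 80 °C
Reagents that add atoms: 2,4,6-trichlorobenzoyl chloride, O=C(Cl)c1c(Cl)cc(Cl)cc1Cl (supplies the aroyl part of 32)
Why: Yamaguchi-type esterification through mixed anhydride 32, run without DMAP, should acylate the hindered axial allylic alcohol at O9 with retention and without isomerising the (Z)-angeloyl group to the (E)-tigloyl group.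

Step 20
Reactants: 33 angelate bis-silyl ether
Product: 34 (1Z,2S,3aR,5S,6S,7S,7aR)-1-ethylidene-2,6-dihydroxy-4-methylidene-7-(propan-2-yl)octahydro-1H-inden-5-yl (2Z)-2-methylbut-2-enoate
Conditions: HF·pyridine, pyridine, THF, 0 °C → rt
Reagents that add atoms: none
Why: Fluoride-driven cleavage of both silyl ethers (desilylation); the trans-diaxial arrangement of O8 and O9 should rule out angeloyl migration.

Step 21
Reactants: 34 diol; 35 acetic anhydride
Product: 36 (1Z,2S,3aR,5S,6S,7S,7aR)-2-(acetyloxy)-1-ethylidene-6-hydroxy-4-methylidene-7-(propan-2-yl)octahydro-1H-inden-5-yl (2Z)-2-methylbut-2-enoate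
Conditions: 35 (1.2 equiv), pyridine, CH2Cl2, 0 °C
Reagents that add atoms: none
Why: Site-selective acylation: the ring A hydroxyl at C4 is far more accessible than the axial C8 hydroxyl flanked by the isopropyl-bearing C7 and the acyloxy-bearing C9.

**Compound list**

1 | (4R)-4-[(tert-butyldimethylsilyl)oxy]cyclopent-2-en-1-one | O=C1C=C[C@H](O[Si](C)(C)C(C)(C)C)C1 | starting material
2 | vinylmagnesium bromide | C=C[Mg]Br | starting material
3 | (3S,4R)-4-[(tert-butyldimethylsilyl)oxy]-3-ethenylcyclopentan-1-one | O=C1C[C@@H](C=C)[C@H](O[Si](C)(C)C(C)(C)C)C1 | intermediate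
4 | (4S)-4-ethenylcyclopent-2-en-1-one | C=C[C@@H]1CC(=O)C=C1 | intermediate
5 | (4S)-4-ethenyl-2-iodocyclopent-2-en-1-one | C=C[C@@H]1CC(=O)C(I)=C1 | intermediate
6 | (1S,4S)-4-ethenyl-2-iodocyclopent-2-en-1-ol | C=C[C@@H]1C[C@H](O)C(I)=C1 | intermediate
7 | tert-butyl{[(1S,4S)-4-ethenyl-2-iodocyclopent-2-en-1-yl]oxy}dimethylsilane | C=C[C@@H]1C[C@H](O[Si](C)(C)C(C)(C)C)C(I)=C1 | intermediate
8 | N-methoxy-N-methylacetamide | CC(=O)N(C)OC | starting material
9 | {(3S,5S)-5-[(tert-butyldimethylsilyl)oxy]-3-ethenylcyclopent-1-en-1-yl}lithium | C=C[C@@H]1C[C@H](O[Si](C)(C)C(C)(C)C)C([Li])=C1 | intermediate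
10 | 1-{(3S,5S)-5-[(tert-butyldimethylsilyl)oxy]-3-ethenylcyclopent-1-en-1-yl}ethan-1-one | C=C[C@@H]1C[C@H](O[Si](C)(C)C(C)(C)C)C(C(C)=O)=C1 | intermediate
11 | (1R)-1-{(3S,5S)-5-[(tert-butyldimethylsilyl)oxy]-3-ethenylcyclopent-1-en-1-yl}ethan-1-ol | C=C[C@@H]1C[C@H](O[Si](C)(C)C(C)(C)C)C([C@@H](C)O)=C1 | intermediate
12 | 3-methylbutanoyl chloride | CC(C)CC(=O)Cl | starting material
13 | (1R)-1-{(3S,5S)-5-[(tert-butyldimethylsilyl)oxy]-3-ethenylcyclopent-1-en-1-yl}ethyl 3-methylbutanoate | C=C[C@@H]1C[C@H](O[Si](C)(C)C(C)(C)C)C([C@@H](C)OC(=O)CC(C)C)=C1 | intermediate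
14 | tert-butyl{[(1S,4S)-4-ethenyl-2-[(1R)-1-({(1E)-3-methyl-1-[(trimethylsilyl)oxy]but-1-en-1-yl}oxy)ethyl]cyclopent-2-en-1-yl]oxy}dimethylsilane (isopropyl cis to the allylic oxygen) | C=C[C@@H]1C[C@H](O[Si](C)(C)C(C)(C)C)C([C@@H](C)O/C(O[Si](C)(C)C)=C\C(C)C)=C1 | intermediate
15 | trimethylsilyl (2S)-2-{(1R,2Z,3S,5S)-3-[(tert-butyldimethylsilyl)oxy]-5-ethenyl-2-ethylidenecyclopentyl}-3-methylbutanoate | C=C[C@@H]1C[C@H](O[Si](C)(C)C(C)(C)C)/C(=C\C)[C@H]1[C@H](C(C)C)C(=O)O[Si](C)(C)C | intermediate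
16 | (2S)-2-{(1R,2Z,3S,5S)-3-[(tert-butyldimethylsilyl)oxy]-5-ethenyl-2-ethylidenecyclopentyl}-3-methylbutanoic acid | C=C[C@@H]1C[C@H](O[Si](C)(C)C(C)(C)C)/C(=C\C)[C@H]1[C@H](C(C)C)C(=O)O | intermediate
17 | (2S)-2-{(1R,2Z,3S,5S)-3-[(tert-butyldimethylsilyl)oxy]-5-ethenyl-2-ethylidenecyclopentyl}-N-methoxy-N,3-dimethylbutanamide | C=C[C@@H]1C[C@H](O[Si](C)(C)C(C)(C)C)/C(=C\C)[C@H]1[C@H](C(C)C)C(=O)N(C)OC | intermediate
18 | (4-methoxyphenyl)methanol | COc1ccc(CO)cc1 | starting material
19 | tributyl(iodomethyl)stannane | CCCC[Sn](CCCC)(CCCC)CI | starting material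
20 | tributyl{[(4-methoxyphenyl)methoxy]methyl}stannane | CCCC[Sn](CCCC)(CCCC)COCc1ccc(OC)cc1 | intermediate
21 | {[(4-methoxyphenyl)methoxy]methyl}lithium | [Li]COCc1ccc(OC)cc1 | intermediate
22 | (3S)-3-{(1R,2Z,3S,5S)-3-[(tert-butyldimethylsilyl)oxy]-5-ethenyl-2-ethylidenecyclopentyl}-1-[(4-methoxyphenyl)methoxy]-4-methylpentan-2-one | C=C[C@@H]1C[C@H](O[Si](C)(C)C(C)(C)C)/C(=C\C)[C@H]1[C@H](C(C)C)C(=O)COCc1ccc(OC)cc1 | intermediate
23 | (2S,3S)-3-{(1R,2Z,3S,5S)-3-[(tert-butyldimethylsilyl)oxy]-5-ethenyl-2-ethylidenecyclopentyl}-1-[(4-methoxyphenyl)methoxy]-4-methylpentan-2-ol | C=C[C@@H]1C[C@H](O[Si](C)(C)C(C)(C)C)/C(=C\C)[C@H]1[C@H](C(C)C)[C@H](O)COCc1ccc(OC)cc1 | intermediate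
24 | (2S,3S)-2-[(tert-butyldimethylsilyl)oxy]-3-{(1R,2Z,3S,5S)-3-[(tert-butyldimethylsilyl)oxy]-5-ethenyl-2-ethylidenecyclopentyl}-1-[(4-methoxyphenyl)methoxy]-4-methylpentane | C=C[C@@H]1C[C@H](O[Si](C)(C)C(C)(C)C)/C(=C\C)[C@H]1[C@H](C(C)C)[C@H](O[Si](C)(C)C(C)(C)C)COCc1ccc(OC)cc1 | intermediate
25 | 1-{(1R,2S,3Z,4S)-4-[(tert-butyldimethylsilyl)oxy]-2-{(2S,3S)-2-[(tert-butyldimethylsilyl)oxy]-1-[(4-methoxyphenyl)methoxy]-4-methylpentan-3-yl}-3-ethylidenecyclopentyl}ethan-1-one | CC(=O)[C@@H]1C[C@H](O[Si](C)(C)C(C)(C)C)/C(=C\C)[C@H]1[C@H](C(C)C)[C@H](O[Si](C)(C)C(C)(C)C)COCc1ccc(OC)cc1 | intermediate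
26 | potassium 1-{(1R,2S,3Z,4S)-4-[(tert-butyldimethylsilyl)oxy]-2-{(2S,3S)-2-[(tert-butyldimethylsilyl)oxy]-1-[(4-methoxyphenyl)methoxy]-4-methylpentan-3-yl}-3-ethylidenecyclopentyl}ethen-1-olate | [K+].C=C([O-])[C@@H]1C[C@H](O[Si](C)(C)C(C)(C)C)/C(=C\C)[C@H]1[C@H](C(C)C)[C@H](O[Si](C)(C)C(C)(C)C)COCc1ccc(OC)cc1 | intermediate
27 | 1-{(1R,2S,3Z,4S)-4-[(tert-butyldimethylsilyl)oxy]-2-{(2S,3S)-2-[(tert-butyldimethylsilyl)oxy]-1-[(4-methoxyphenyl)methoxy]-4-methylpentan-3-yl}-3-ethylidenecyclopentyl}ethenyl trifluoromethanesulfonate | C=C(OS(=O)(=O)C(F)(F)F)[C@@H]1C[C@H](O[Si](C)(C)C(C)(C)C)/C(=C\C)[C@H]1[C@H](C(C)C)[C@H](O[Si](C)(C)C(C)(C)C)COCc1ccc(OC)cc1 | intermediate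
28 | 1-{(1R,2S,3Z,4S)-4-[(tert-butyldimethylsilyl)oxy]-2-{(2S,3S)-2-[(tert-butyldimethylsilyl)oxy]-1-hydroxy-4-methylpentan-3-yl}-3-ethylidenecyclopentyl}ethenyl trifluoromethanesulfonate | C=C(OS(=O)(=O)C(F)(F)F)[C@@H]1C[C@H](O[Si](C)(C)C(C)(C)C)/C(=C\C)[C@H]1[C@H](C(C)C)[C@H](O[Si](C)(C)C(C)(C)C)CO | intermediate
29 | 1-{(1R,2S,3Z,4S)-4-[(tert-butyldimethylsilyl)oxy]-2-{(2S,3S)-2-[(tert-butyldimethylsilyl)oxy]-4-methyl-1-oxopentan-3-yl}-3-ethylidenecyclopentyl}ethenyl trifluoromethanesulfonate | C=C(OS(=O)(=O)C(F)(F)F)[C@@H]1C[C@H](O[Si](C)(C)C(C)(C)C)/C(=C\C)[C@H]1[C@H](C(C)C)[C@H](O[Si](C)(C)C(C)(C)C)C=O | intermediate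
30 | (1Z,2S,3aR,5S,6S,7S,7aR)-2,6-bis[(tert-butyldimethylsilyl)oxy]-1-ethylidene-4-methylidene-7-(propan-2-yl)octahydro-1H-inden-5-ol | C=C1[C@@H]2C[C@H](O[Si](C)(C)C(C)(C)C)/C(=C\C)[C@H]2[C@H](C(C)C)[C@H](O[Si](C)(C)C(C)(C)C)[C@H]1O | intermediate
31 | (2Z)-2-methylbut-2-enoic acid (angelic acid) | C/C=C(/C)C(=O)O | starting material
32 | (2Z)-2-methylbut-2-enoic 2,4,6-trichlorobenzoic anhydride | C/C=C(/C)C(=O)OC(=O)c1c(Cl)cc(Cl)cc1Cl | intermediate
33 | (1Z,2S,3aR,5S,6S,7S,7aR)-2,6-bis[(tert-butyldimethylsilyl)oxy]-1-ethylidene-4-methylidene-7-(propan-2-yl)octahydro-1H-inden-5-yl (2Z)-2-methylbut-2-enoate | C=C1[C@@H]2C[C@H](O[Si](C)(C)C(C)(C)C)/C(=C\C)[C@H]2[C@H](C(C)C)[C@H](O[Si](C)(C)C(C)(C)C)[C@H]1OC(=O)/C(C)=C\C | intermediate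
34 | (1Z,2S,3aR,5S,6S,7S,7aR)-1-ethylidene-2,6-dihydroxy-4-methylidene-7-(propan-2-yl)octahydro-1H-inden-5-yl (2Z)-2-methylbut-2-enoate | C=C1[C@@H]2C[C@H](O)/C(=C\C)[C@H]2[C@H](C(C)C)[C@H](O)[C@H]1OC(=O)/C(C)=C\C | intermediate
35 | acetic anhydride | CC(=O)OC(C)=O | starting material
36 | (1Z,2S,3aR,5S,6S,7S,7aR)-2-(acetyloxy)-1-ethylidene-6-hydroxy-4-methylidene-7-(propan-2-yl)octahydro-1H-inden-5-yl (2Z)-2-methylbut-2-enoate | C=C1[C@@H]2C[C@H](OC(C)=O)/C(=C\C)[C@H]2[C@H](C(C)C)[C@H](O)[C@H]1OC(=O)/C(C)=C\C | target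

**Count and risks**

Total step count: 21. Longest linear sequence: 20 steps (steps 1–9 and 11–21; step 10 is a side branch).

Steps most likely to fail:

Step 18. The alkenylchromium may add to the wrong face of the aldehyde, leaving O9 equatorial and cis to O8. The fallback sets out from 29 and comes back to the route at 33. The crude cyclisation product (30 together with its C9 epimer, not separated) would be oxidised with Dess–Martin periodinane to the α-methylene ketone (1Z,2S,3aR,6S,7S,7aR)-2,6-bis[(tert-butyldimethylsilyl)oxy]-1-ethylidene-4-methylidene-7-(propan-2-yl)octahydro-5H-inden-5-one F1. Luche reduction (NaBH4, CeCl3·7H2O, MeOH, −78 °C) should then give the equatorial alcohol, the C9 epimer of 30, F2, because hydride enters axially, anti to the axial silyloxy group on the neighbouring carbon. Mitsunobu esterification of F2 with angelic acid 31 (PPh3, diisopropyl azodicarboxylate, toluene, 0 °C) should invert C9 and give 33 directly, so stereocontrol at C9 moves from the C–C bond formation to a ketone reduction followed by SN2 inversion.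

Step 8. Ketene acetal geometry may be incompletely controlled in the deprotonation of the hindered isovalerate, or a boat transition state may leak in, either of which would erode the configuration at C7. The fallback sets out from 11 and comes back at 16; it fixes the enol ether geometry in a separate, stereoretentive step. 2-Methylpropanal would be converted by Stork–Zhao olefination ((iodomethyl)triphenylphosphonium iodide, NaN(SiMe3)2, THF, −78 °C) into (1Z)-1-iodo-3-methylbut-1-ene F3. Copper-catalysed C–O coupling of 11 with F3 (CuI, 3,4,7,8-tetramethyl-1,10-phenanthroline, Cs2CO3, toluene, 80 °C) should give the allyl (Z)-vinyl ether F4. Heating F4 to 120 °C should bring about the aliphatic Claisen rearrangement through the same chair to give the aldehyde (2S)-2-{(1R,2Z,3S,5S)-3-[(tert-butyldimethylsilyl)oxy]-5-ethenyl-2-ethylidenecyclopentyl}-3-methylbutanal F5. Pinnick oxidation (NaClO2, NaH2PO4, 2-methylbut-2-ene, t-BuOH–H2O) should then give 16.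

Step 21. Site selectivity may be lost in the acetylation (diacetate or acylation at O8). The fallback sets out from 33 and comes back at 36; the two silyl ethers are removed one after the other instead of together. Brief treatment of 33 with HF·pyridine/pyridine at 0 °C should cleave only the less hindered ring A silyl ether to give the mono-silyl ether F6. Acetylation (35, DMAP, pyridine, CH2Cl2) should give the acetate F7 with O8 still silylated, and HF·pyridine at room temperature should then give 36.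

Further compounds
F1 | step 18 | (1Z,2S,3aR,6S,7S,7aR)-2,6-bis[(tert-butyldimethylsilyl)oxy]-1-ethylidene-4-methylidene-7-(propan-2-yl)octahydro-5H-inden-5-one | C=C1[C@@H]2C[C@H](O[Si](C)(C)C(C)(C)C)/C(=C\C)[C@H]2[C@H](C(C)C)[C@H](O[Si](C)(C)C(C)(C)C)C1=O
F2 | step 18 | (1Z,2S,3aR,5R,6S,7S,7aR)-2,6-bis[(tert-butyldimethylsilyl)oxy]-1-ethylidene-4-methylidene-7-(propan-2-yl)octahydro-1H-inden-5-ol | C=C1[C@@H]2C[C@H](O[Si](C)(C)C(C)(C)C)/C(=C\C)[C@H]2[C@H](C(C)C)[C@H](O[Si](C)(C)C(C)(C)C)[C@@H]1O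
F3 | step 8 | (1Z)-1-iodo-3-methylbut-1-ene | CC(C)/C=C\I
F4 | step 8 | tert-butyl{[(1S,4S)-4-ethenyl-2-[(1R)-1-{[(1Z)-3-methylbut-1-en-1-yl]oxy}ethyl]cyclopent-2-en-1-yl]oxy}dimethylsilane | C=C[C@@H]1C[C@H](O[Si](C)(C)C(C)(C)C)C([C@@H](C)O/C=C\C(C)C)=C1
F5 | step 8 | (2S)-2-{(1R,2Z,3S,5S)-3-[(tert-butyldimethylsilyl)oxy]-5-ethenyl-2-ethylidenecyclopentyl}-3-methylbutanal | C=C[C@@H]1C[C@H](O[Si](C)(C)C(C)(C)C)/C(=C\C)[C@H]1[C@H](C(C)C)C=O
F6 | step 21 | (1Z,2S,3aR,5S,6S,7S,7aR)-6-[(tert-butyldimethylsilyl)oxy]-1-ethylidene-2-hydroxy-4-methylidene-7-(propan-2-yl)octahydro-1H-inden-5-yl (2Z)-2-methylbut-2-enoate | C=C1[C@@H]2C[C@H](O)/C(=C\C)[C@H]2[C@H](C(C)C)[C@H](O[Si](C)(C)C(C)(C)C)[C@H]1OC(=O)/C(C)=C\C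
F7 | step 21 | (1Z,2S,3aR,5S,6S,7S,7aR)-2-(acetyloxy)-6-[(tert-butyldimethylsilyl)oxy]-1-ethylidene-4-methylidene-7-(propan-2-yl)octahydro-1H-inden-5-yl (2Z)-2-methylbut-2-enoate | C=C1[C@@H]2C[C@H](OC(C)=O)/C(=C\C)[C@H]2[C@H](C(C)C)[C@H](O[Si](C)(C)C(C)(C)C)[C@H]1OC(=O)/C(C)=C\C
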